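- Slow is the wrong word for Friday's flask: target creeps from 21.7 % at 50.0 min to 24.4 % at 120 min, while starting material falls to 0.2 %, so I ask what end state it is approaching.

all flasks: starting material 41 mM; protic impurity 2.05 mM
- Friday's: reagent 82 mM; temperature 60 °C; the very flask that is asked about, followed so far
- Monday's: reagent 41 mM; temperature 55 °C; run made earlier
- flask: reagent 82.0 mM; temperature 60 °C; time 2.5 h

| run | time / min | target / % | starting material / % |
|---|---|---|---|
| Friday's | 10.0 | 7.5 | 57.1 |
| Friday's | 20.0 | 13.1 | 34.9 |
| Friday's | 50.0 | 21.7 | 6.9 |
| Friday's | 120 | 24.4 | 0.2 |
| Monday's | 2.50 | 0.7 | 88.9 |
| Monday's | 6.00 | 0.8 | 80.4 |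
| Monday's | 15.0 | 3.6 | 62.9 |
| Monday's | 30.0 | 7.7 | 40.5 |

(each reading ± 0.5 percentage points)

- target, in percent of the starting material first charged, at 2.5 h
- the remedy with the largest gain of target, or "none" below 2 percentage points (gamma / theta / beta / alpha / none)
- target present, with what was taken out counted in, in percent of the starting material first charged, after beta
- target present, with what was taken out counted in, in percent of the starting material first charged, after alpha

- gamma: change nothing and wait 2.5 h more
- theta: at 2.5 h raise the temperature by 25 K, then wait 2.5 h
- beta: at 2.5 h take out 90 % of the target then present, then wait 2.5 h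
- alpha: at 2.5 h add reagent, 50.0 % of the amount charged, then wait 2.5 h

- a species is counted by the starting material in it: one side product counts as two
- target that was removed still counts
- steps that have been proposed: starting material + protic impurity -> quenched substrate; starting material -> intermediate; starting material + target -> side product; reagent + intermediate -> target; target <-> isomer of the product
- additions bring no volume worth counting

- If the protic impurity quenches one starting material each, it claims 5.00 % of the charge.
- Friday's last reading gives 25.7 % for the number I carry: the stall share, target over the charge that is neither starting material nor quenched substrate.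
- When you come at 2.5 h, I expect target at 24.5 %, and waiting should add little.
- Don't add reagent: Friday's flask was charged with reagent at twice the starting material, more than the charge can use if each intermediate takes one.
- If you take out 90 % of the target and what stays in the flask returns to the stall share, the total, with what was taken out counted in, comes by my reckoning to 40.8 %.
- I can't read what heat does, because Monday's run changes temperature and reagent together; beta is my choice unless heat moves the share.
- The forecast says 24.6 %, beta, 40.8 % after beta and 24.7 % after alpha, with “Theta's shift is unknown but probably small”.
- The flask gives 24.3 %, 40.1 % after beta and 24.3 % after alpha; the best remedy is theta, gaining 18 percentage points against 16 points for beta.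

    starting material + protic impurity → quenched substrate (k = 23.6 M⁻¹ min⁻¹, Ea = 39.0 kJ mol⁻¹)
    starting material → intermediate (k = 0.0494 min⁻¹, Ea = 107 kJ mol⁻¹)
    starting material + target → side product (k = 0.526 M⁻¹ min⁻¹, Ea = 51.0 kJ mol⁻¹)
    reagent + intermediate → target (k = 0.796 M⁻¹ min⁻¹, Ea = 68.0 kJ mol⁻¹)
    target ⇌ isomer of the product (K = 2.57, k = 0.119 min⁻¹, Ea = 110 kJ mol⁻¹, ΔH = −36.0 kJ mol⁻¹)
    (constants at 60 °C)

- In this flask, target and isomer of the product relax, both ways together, with a half-life of 4.19 min, far shorter than the 2.5 h of the run, and a tenfold wait barely moves target. The stall share at 2.5 h comes out at 25.6 %. The neighbour flask with 160 mM of starting material stands lower at 2.5 h: its reagent, there the limiting reagent, stands at 0.0955 % of its charge, its intermediate at 37.6 %, and its stall share at 11.7 %.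

(All runs were computed with constants of no real substance; scatter was added.)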